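The flavone is cut at the aryl ether bond O1–C8a of ring C. The precursor is an open-chain 1,3-diketone whose ring A is a 2,3,4,5-tetramethoxyphenyl ketone and whose ring B carries the 3'-oxygen as a pivalate. Anodic oxidation in hexafluoroisopropanol joins the enol oxygen to the only C–H carbon of ring A, the future C8a, which lies ortho to the acyl-bearing carbon C4a and para to the methoxy group at C6. Ring C thus forms in one dehydrogenative operation, with no halogen or phenol needed on ring A. The pivalate deactivates ring B, survives the enolate acylation that builds the diketone, and is later removed by carbonate in methanol.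

Key step: step 5

Remark: the 1,3-diketone is drawn as the diketo form although it should exist mainly as the chelated enol, the form that reacts in the key step; both starting materials are taken as purchasable.

Step 1
Reactants: 1 1,2,3,4-tetramethoxybenzene
Product: 2 1-(2,3,4,5-tetramethoxyphenyl)ethan-1-one
Conditions: AcOH (1.2 equiv), (CF3CO)2O (3 equiv), 85% H3PO4 (0.5 equiv), CH2Cl2, 0 → 25 °C
Reagents that add atoms: acetic acid, CC(=O)O
Why: Friedel–Crafts acylation by the mixed anhydride acetyl trifluoroacetate: both free positions of 1 are equivalent and activated by an ortho and a para methoxy group, the ketone product is deactivated towards a second acylation, and without a chelating Lewis acid the methoxy group next to the new carbonyl should stay intact.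

Step 2
Reactants: 3 3-hydroxy-4,5-dimethoxybenzoic acid
Product: 4 3-(2,2-dimethylpropanoyloxy)-4,5-dimethoxybenzoic acid
Conditions: PivCl (1.2 equiv), NaOH (2.2 equiv), H2O/THF, 0 °C; then 1 M HCl to pH 2
Reagents that add atoms: pivaloyl chloride, CC(C)(C)C(=O)Cl
Why: Schotten–Baumann O-acylation: in aqueous hydroxide the phenoxide is much more nucleophilic than the carboxylate, and any mixed anhydride formed at the acid is hydrolysed again before acidification, so only the aryl pivalate should remain.

Step 3
Reactants: 4 3-(2,2-dimethylpropanoyloxy)-4,5-dimethoxybenzoic acid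
Product: 5 3-(2,2-dimethylpropanoyloxy)-4,5-dimethoxybenzoyl chloride
Conditions: (COCl)2 (1.3 equiv), DMF (cat.), CH2Cl2, 0 → 25 °C; evaporate, use crude
Reagents that add atoms: oxalyl chloride, O=C(Cl)C(=O)Cl
Why: Acid chloride formation through the catalytic chloroiminium (Vilsmeier-type) species from DMF and oxalyl chloride, conditions that leave the aryl pivalate and the methyl ethers untouched; the crude chloride is used at once.

Step 4
Reactants: 2 1-(2,3,4,5-tetramethoxyphenyl)ethan-1-one; 5 3-(2,2-dimethylpropanoyloxy)-4,5-dimethoxybenzoyl chloride
Product: 7 1-(2,3,4,5-tetramethoxyphenyl)-3-[3-(2,2-dimethylpropanoyloxy)-4,5-dimethoxyphenyl]propane-1,3-dione, via lithium 1-(2,3,4,5-tetramethoxyphenyl)ethen-1-olate 6 (not isolated)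
Conditions: LiN(SiMe3)2 (2.2 equiv), THF, −78 °C; then 5 in THF, −78 → −20 °C; 1 M HCl quench
Reagents that add atoms: none
Why: Crossed Claisen-type C-acylation of a preformed lithium enolate by an aroyl chloride: the second equivalent of amide base converts the diketone into its unreactive enolate as it forms, no alkoxide is released, and at −78 °C the acid chloride should outcompete the hindered aryl pivalate for the enolate by a wide margin.

Step 5
Reactants: 7 1-(2,3,4,5-tetramethoxyphenyl)-3-[3-(2,2-dimethylpropanoyloxy)-4,5-dimethoxyphenyl]propane-1,3-dione
Product: 8 2,3-dimethoxy-5-(5,6,7,8-tetramethoxy-4-oxo-4H-chromen-2-yl)phenyl 2,2-dimethylpropanoate (3'-O-pivaloyl-5,6,7,8,4',5'-hexamethoxyflavone)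
Conditions: undivided cell, graphite anode, Pt cathode, n-Bu4NPF6 (0.1 M), (CF3)2CHOH (dry, substrate 0.05 M), constant current 5 mA cm−2, 2.2 F mol−1, 25 °C
Reagents that add atoms: none
Why: Proposed new method: the anode should take one electron from the enolised diketone, mainly from ring A with its four methoxy groups (the future C5 and C8 methoxy groups are para to each other), the enol oxygen on the ring B side then adds to the radical cation at the free carbon C8a, and a second electron transfer with loss of two protons (balanced by dihydrogen evolution from the solvent at the cathode) gives the pyranone, first as its O-protonated form, which is harder to oxidise than the starting enol. The closest known reaction types are anodic dehydrogenative C–O cyclisations of electron-rich arenes in fluorinated alcohols (benzoxazoles from anilides, benzocoumarins from biaryl-2-carboxylic acids) and, for the same bond, copper-catalysed O-arylation of 2-haloaryl 1,3-diketones. Ring C closes as a six-membered ring in a 6-endo-trig-type ortho-annulation, oxygen attacking the arene carbon next to the acyl-bearing carbon so that the C4a–C8a bond lies inside the new ring; no stereocentre is formed. The step needs ring A to react before ring B, the C–H carbon before the methoxy-bearing ortho carbon, and oxygen before the central carbon: ring B has only two methoxy groups and an acyloxy group that withdraws electron density, so it should be oxidised at higher potential; addition at the C–H carbon is made irreversible by proton loss whereas addition at the C–OMe carbon can revert; and a bond from the central carbon to either ring would require a four-membered ring. No base is added, so the neutral enol and not the easily dimerised enolate is oxidised, and hexafluoroisopropanol stabilises the radical cation without trapping it.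

Step 6
Reactants: 8 2,3-dimethoxy-5-(5,6,7,8-tetramethoxy-4-oxo-4H-chromen-2-yl)phenyl 2,2-dimethylpropanoate
Product: 9 3'-hydroxy-5,6,7,8,4',5'-hexamethoxyflavone
Conditions: K2CO3 (2 equiv), MeOH/THF, 25–40 °C; then 1 M HCl to pH 4
Reagents that add atoms: none
Why: Base-mediated methanolysis (transesterification) of an aryl ester: the phenoxide is a good leaving group, so the pivalate should cleave near room temperature under conditions too mild to open the pyranone ring or touch the methyl ethers.

Compound list
1 | 1,2,3,4-tetramethoxybenzene | COc1ccc(OC)c(OC)c1OC | starting material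
2 | 1-(2,3,4,5-tetramethoxyphenyl)ethan-1-one | CC(=O)c1cc(OC)c(OC)c(OC)c1OC | intermediate
3 | 3-hydroxy-4,5-dimethoxybenzoic acid | OC(=O)c1cc(O)c(OC)c(OC)c1 | starting material
4 | 3-(2,2-dimethylpropanoyloxy)-4,5-dimethoxybenzoic acid | CC(C)(C)C(=O)Oc1cc(C(=O)O)cc(OC)c1OC | intermediate
5 | 3-(2,2-dimethylpropanoyloxy)-4,5-dimethoxybenzoyl chloride | CC(C)(C)C(=O)Oc1cc(C(=O)Cl)cc(OC)c1OC | intermediate
6 | lithium 1-(2,3,4,5-tetramethoxyphenyl)ethen-1-olate | [Li+].[O-]C(=C)c1cc(OC)c(OC)c(OC)c1OC | intermediate (not isolated)
7 | 1-(2,3,4,5-tetramethoxyphenyl)-3-[3-(2,2-dimethylpropanoyloxy)-4,5-dimethoxyphenyl]propane-1,3-dione | COc1cc(C(=O)CC(=O)c2cc(OC)c(OC)c(OC)c2OC)cc(OC(=O)C(C)(C)C)c1OC | intermediate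
8 | 2,3-dimethoxy-5-(5,6,7,8-tetramethoxy-4-oxo-4H-chromen-2-yl)phenyl 2,2-dimethylpropanoate | COc1cc(-c2cc(=O)c3c(OC)c(OC)c(OC)c(OC)c3o2)cc(OC(=O)C(C)(C)C)c1OC | intermediate
9 | 3'-hydroxy-5,6,7,8,4',5'-hexamethoxyflavone | COc1cc(-c2cc(=O)c3c(OC)c(OC)c(OC)c(OC)c3o2)cc(O)c1OC | target

Total step count: 6. Longest linear sequence: 5 steps (3 → 4 → 5 → 7 → 8 → 9); ketone 2 is made in one step and joins at step 4.

Steps most likely to fail

Step 5 (Proposed new method). What may go wrong:
- electron removal from ring B or from traces of diketonate instead of ring A;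
- oxygen attack at the methoxy-bearing ortho carbon, followed by loss of methanol;
- over-oxidation of the electron-rich product;
- fouling of the anode by oligomers.

Fallback, known chemistry only: the same O1–C8a bond is made by Ullmann-type C–O coupling of an aryl bromide. The fallback sets out from ketone 2. Electrophilic bromination of its single free ring position (NBS, MeCN, 25 °C, no initiator) should give 1-(2-bromo-3,4,5,6-tetramethoxyphenyl)ethan-1-one F1. Deprotonation with LiN(SiMe3)2 (THF, −78 °C) gives lithium 1-(2-bromo-3,4,5,6-tetramethoxyphenyl)ethen-1-olate F2. Acylation of F2 by acid chloride 5, as in step 4, gives 1-(2-bromo-3,4,5,6-tetramethoxyphenyl)-3-[3-(2,2-dimethylpropanoyloxy)-4,5-dimethoxyphenyl]propane-1,3-dione F3. Intramolecular O-arylation of the diketonate (CuI 10 mol %, K2CO3, DMF, 100 °C) then closes ring C and comes back to the route at flavone pivalate 8. Any material that loses the pivalate under the carbonate is already target 9.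

Step 4. What may go wrong: acylation of the enolate at oxygen, a second acylation of the product diketonate, or transfer of the pivaloyl group from ring B to the enolate.

Fallback: the carbon–carbon bond is made by aldol addition and the oxidation level is adjusted afterwards. The fallback sets out from acid chloride 5. Rosenmund reduction (H2, Pd/BaSO4, 2,6-lutidine, THF) should give 5-formyl-2,3-dimethoxyphenyl 2,2-dimethylpropanoate F4. Addition of enolate 6 (from ketone 2 and LiN(SiMe3)2, THF, −78 °C, cold quench) gives racemic 5-[1-hydroxy-3-oxo-3-(2,3,4,5-tetramethoxyphenyl)propyl]-2,3-dimethoxyphenyl 2,2-dimethylpropanoate F5. Oxidation of the secondary alcohol with Dess–Martin periodinane (NaHCO3, CH2Cl2) comes back to the route at diketone 7.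

Step 1. What may go wrong: sluggish acylation at a position flanked by a methoxy group. If a stronger Lewis acid is brought in to force it, chelation-assisted loss of the methyl group ortho to the new ketone may follow.

Fallback: directed ortho-metalation replaces electrophilic substitution. The fallback sets out from 1. Lithiation next to a methoxy group (n-BuLi, TMEDA, THF, 0 °C) should give (2,3,4,5-tetramethoxyphenyl)lithium F6. Reaction with N-methoxy-N-methylacetamide (−78 → 0 °C, aqueous NH4Cl work-up) comes back to the route at ketone 2.

Further compounds
F1 | step 5 | 1-(2-bromo-3,4,5,6-tetramethoxyphenyl)ethan-1-one | CC(=O)c1c(Br)c(OC)c(OC)c(OC)c1OC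
F2 | step 5 | lithium 1-(2-bromo-3,4,5,6-tetramethoxyphenyl)ethen-1-olate | [Li+].[O-]C(=C)c1c(Br)c(OC)c(OC)c(OC)c1OC
F3 | step 5 | 1-(2-bromo-3,4,5,6-tetramethoxyphenyl)-3-[3-(2,2-dimethylpropanoyloxy)-4,5-dimethoxyphenyl]propane-1,3-dione | COc1cc(C(=O)CC(=O)c2c(Br)c(OC)c(OC)c(OC)c2OC)cc(OC(=O)C(C)(C)C)c1OC
F4 | step 4 | 5-formyl-2,3-dimethoxyphenyl 2,2-dimethylpropanoate | CC(C)(C)C(=O)Oc1cc(C=O)cc(OC)c1OC
F5 | step 4 | racemic 5-[1-hydroxy-3-oxo-3-(2,3,4,5-tetramethoxyphenyl)propyl]-2,3-dimethoxyphenyl 2,2-dimethylpropanoate | COc1cc(C(O)CC(=O)c2cc(OC)c(OC)c(OC)c2OC)cc(OC(=O)C(C)(C)C)c1OC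
F6 | step 1 | (2,3,4,5-tetramethoxyphenyl)lithium | [Li]c1cc(OC)c(OC)c(OC)c1OC
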